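**Retrosynthetic overview**

1. 12 ⇐ 11: the two aryl pivalates are removed last.
2. 11 ⇐ 9 (through epoxide 10): the tetrahydrofuran, the only ring formed, is closed last as in the presumed biosynthesis. The E-styrene of the acyclic norlignan diol is epoxidised face-selectively and the primary hydroxyl opens the epoxide 5-exo with inversion, which sets ring C5 and the exocyclic carbinol carbon in one operation.
3. 9 ⇐ 8 + 3: cross-metathesis attaches the second aryl ring as the E-styrene.
4. 8 ⇐ 5 + 6: a catalytic asymmetric anti-selective allylboration sets ring C3 and C4.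
5. 5 ⇐ 3 + 4 and 3 ⇐ 1 + 2: one styrene, 3, supplies both aryl rings.

Assumption: the SMILES is read as (3S,4R,5S)-4-(4-hydroxy-3-methoxyphenyl)-5-[(R)-hydroxy(4-hydroxy-3-methoxyphenyl)methyl]oxolan-3-ol, the all-cis ring (locants below follow this name); compounds are numbered by first appearance in the forward route.

**Route**

Step 1
Reactants: 1 2-methoxy-4-vinylphenol; 2 pivaloyl chloride
Product: 3 2-methoxy-4-vinylphenyl pivalate
Conditions: PivCl (1.1 equiv), Et3N (1.5 equiv), DMAP (5 mol%), CH2Cl2, 0 °C to rt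
Reagents that add atoms: pivaloyl chloride (2), CC(C)(C)C(=O)Cl
Why: DMAP-catalysed O-acylation of the phenol gives a hindered aryl ester that survives the later pH 10.5 oxidation and makes the aryl ring electron-poor enough that the benzylic epoxide of step 5 does not ionise; no stereocentre is formed.

Step 2
Reactants: 3 2-methoxy-4-vinylphenyl pivalate; 4 allylboronic acid pinacol ester
Product: 5 2-methoxy-4-[(1E)-3-(4,4,5,5-tetramethyl-1,3,2-dioxaborolan-2-yl)prop-1-en-1-yl]phenyl pivalate
Conditions: 4 (2 equiv), second-generation Hoveyda–Grubbs catalyst RuCl2(H2IMes)(=CH-C6H4-2-OiPr) (3 mol%), CH2Cl2, 40 °C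
Reagents that add atoms: allylboronic acid pinacol ester (4), C=CCB1OC(C)(C)C(C)(C)O1
Why: Olefin cross-metathesis of a styrene with the allylboronate releases ethylene and gives the thermodynamically preferred E-γ-aryl allylboronate, whose E geometry later fixes the anti relationship; no stereocentre is formed.

Step 3
Reactants: 5 the E-γ-aryl allylboronate; 6 (tert-butyldimethylsilyloxy)acetaldehyde
Product: 8 (2S,3R)-3-(3-methoxy-4-pivaloyloxyphenyl)pent-4-ene-1,2-diol, via pinacol borate 7 (not isolated)
Conditions: (S)-TRIP [(S)-3,3'-bis(2,4,6-triisopropylphenyl)-1,1'-binaphthyl-2,2'-diyl hydrogen phosphate] (5 mol%), 4 Å MS, toluene, −30 to 0 °C; then HCl (1 M in MeOH), rt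
Reagents that add atoms: (tert-butyldimethylsilyloxy)acetaldehyde (6), O=CCO[Si](C)(C)C(C)(C)C
Why: Chiral phosphoric acid-catalysed allylboration (Antilla type) runs through a closed chair Zimmerman–Traxler transition state in which the E-γ-aryl group is equatorial, giving the anti carbinol/aryl pair, while (S)-TRIP directs attack to the Si face of the aldehyde (mirror image of the Re-face preference of (R)-TRIP) to give 2S and hence 2S,3R; acidic methanol then cleaves the borate and the primary silyl ether.

Step 4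
Reactants: 8 (2S,3R)-3-(3-methoxy-4-pivaloyloxyphenyl)pent-4-ene-1,2-diol; 3 2-methoxy-4-vinylphenyl pivalate
Product: 9 (2S,3R,4E)-3,5-bis(3-methoxy-4-pivaloyloxyphenyl)pent-4-ene-1,2-diol
Conditions: 3 (3 equiv), second-generation Hoveyda–Grubbs catalyst RuCl2(H2IMes)(=CH-C6H4-2-OiPr) (5 mol%), 1,4-benzoquinone (10 mol%), CH2Cl2, 40 °C
Reagents that add atoms: 2-methoxy-4-vinylphenyl pivalate (3), C=Cc1ccc(OC(=O)C(C)(C)C)c(OC)c1
Why: Olefin cross-metathesis of the monosubstituted alkene with excess styrene gives the E-styrene under thermodynamic control with loss of ethylene, the free diol is tolerated, and benzoquinone suppresses ruthenium hydride alkene migration that would erase the doubly activated C3 stereocentre; both existing stereocentres are untouched.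

Step 5
Reactants: 9 (2S,3R,4E)-3,5-bis(3-methoxy-4-pivaloyloxyphenyl)pent-4-ene-1,2-diol
Product: 11 (3S,4R,5S)-5-[(R)-hydroxy(3-methoxy-4-pivaloyloxyphenyl)methyl]-4-(3-methoxy-4-pivaloyloxyphenyl)oxolan-3-ol, via epoxy diol 10 (not isolated)
Conditions: Shi ketone (1,2:4,5-di-O-isopropylidene-β-D-erythro-2,3-hexodiulo-2,6-pyranose, 30 mol%), Oxone (2KHSO5·KHSO4·K2SO4), K2CO3, Bu4NHSO4 (5 mol%), MeCN–DMM/aq. Na2B4O7 buffer, pH 10.5, 0 °C; then, on the crude extract, KOtBu (10 mol%), THF, 0 °C
Reagents that add atoms: Oxone, active component potassium peroxymonosulfate KHSO5, [K+].[O-]S(=O)(=O)OO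
Why: Shi asymmetric epoxidation followed by base-catalysed 5-exo-tet epoxide opening: the dioxirane of the D-fructose-derived ketone attacks the E-styrene through the spiro transition state on the face that gives the (R,R)-epoxide 10, as for trans-β-methylstyrene, which fixes the carbinol carbon as R, and the primary alkoxide then opens the epoxide at the non-benzylic carbon with inversion to set ring C5 as S, cis to the aryl group, while the pivalate-deactivated ring and the basic medium suppress benzylic 6-endo and 5-endo opening.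

Step 6
Reactants: 11 the bis-pivalate of the target
Product: 12 (3S,4R,5S)-4-(4-hydroxy-3-methoxyphenyl)-5-[(R)-hydroxy(4-hydroxy-3-methoxyphenyl)methyl]oxolan-3-ol
Conditions: K2CO3 (3 equiv), MeOH, 0 °C to rt, under argon; aq. NH4Cl
Reagents that add atoms: none
Why: Base-mediated transesterification (methanolysis) of the two activated aryl esters frees both phenols under conditions mild enough that the 4-hydroxybenzylic alcohol does not ionise to a quinone methide, so no stereocentre is touched.

**Compound list**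

1 | 2-methoxy-4-vinylphenol | C=Cc1ccc(O)c(OC)c1 | starting material
2 | pivaloyl chloride | CC(C)(C)C(=O)Cl | starting material
3 | 2-methoxy-4-vinylphenyl pivalate | C=Cc1ccc(OC(=O)C(C)(C)C)c(OC)c1 | intermediate
4 | allylboronic acid pinacol ester (2-allyl-4,4,5,5-tetramethyl-1,3,2-dioxaborolane) | C=CCB1OC(C)(C)C(C)(C)O1 | starting material
5 | 2-methoxy-4-[(1E)-3-(4,4,5,5-tetramethyl-1,3,2-dioxaborolan-2-yl)prop-1-en-1-yl]phenyl pivalate | CC(C)(C)C(=O)Oc1ccc(/C=C/CB2OC(C)(C)C(C)(C)O2)cc1OC | intermediate
6 | (tert-butyldimethylsilyloxy)acetaldehyde | O=CCO[Si](C)(C)C(C)(C)C | starting material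
7 | 2-{[(2S,3R)-1-(tert-butyldimethylsilyloxy)-3-(3-methoxy-4-pivaloyloxyphenyl)pent-4-en-2-yl]oxy}-4,4,5,5-tetramethyl-1,3,2-dioxaborolane | CC(C)(C)[Si](C)(C)OC[C@@H](OB1OC(C)(C)C(C)(C)O1)[C@H](C=C)c1ccc(OC(=O)C(C)(C)C)c(OC)c1 | intermediate
8 | (2S,3R)-3-(3-methoxy-4-pivaloyloxyphenyl)pent-4-ene-1,2-diol | OC[C@@H](O)[C@H](C=C)c1ccc(OC(=O)C(C)(C)C)c(OC)c1 | intermediate
9 | (2S,3R,4E)-3,5-bis(3-methoxy-4-pivaloyloxyphenyl)pent-4-ene-1,2-diol | OC[C@@H](O)[C@H](/C=C/c1ccc(OC(=O)C(C)(C)C)c(OC)c1)c1ccc(OC(=O)C(C)(C)C)c(OC)c1 | intermediate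
10 | (2S,3R)-3-(3-methoxy-4-pivaloyloxyphenyl)-3-[(2R,3R)-3-(3-methoxy-4-pivaloyloxyphenyl)oxiran-2-yl]propane-1,2-diol | OC[C@@H](O)[C@@H](c1ccc(OC(=O)C(C)(C)C)c(OC)c1)[C@H]1O[C@@H]1c1ccc(OC(=O)C(C)(C)C)c(OC)c1 | intermediate
11 | (3S,4R,5S)-5-[(R)-hydroxy(3-methoxy-4-pivaloyloxyphenyl)methyl]-4-(3-methoxy-4-pivaloyloxyphenyl)oxolan-3-ol | COc1cc([C@H]2[C@@H]([C@H](O)c3ccc(OC(=O)C(C)(C)C)c(OC)c3)OC[C@H]2O)ccc1OC(=O)C(C)(C)C | intermediate
12 | (3S,4R,5S)-4-(4-hydroxy-3-methoxyphenyl)-5-[(R)-hydroxy(4-hydroxy-3-methoxyphenyl)methyl]oxolan-3-ol | COc1cc([C@H]2[C@@H]([C@H](O)c3ccc(O)c(OC)c3)OC[C@H]2O)ccc1O | target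

**Step count and risks**

Total step count: 6. Longest linear sequence: 6 steps (1 → 3 → 5 → 8 → 9 → 11 → 12).

Steps most likely to fail:

Step 5 (epoxidation and ring closure). The risks are that the catalyst does not override the bias of the neighbouring stereocentre, that the free diol interferes with the dioxirane, or that the epoxide opens at the benzylic carbon (six-membered ether) before the 5-exo closure to the crowded all-cis ring. The fallback sets out from 9 and comes back at 11. It separates the two events with a protecting-group gate. Both hydroxyls of 9 are silylated (Et3SiCl, imidazole, DMF) to give the bis(triethylsilyl) ether F1. The same Shi conditions then give the hydroxyl-free epoxide F2, which can be purified, checked for configuration and freed from any minor diastereomer. Bu4NF in THF at 0 °C then removes both silyl groups, and the ammonium alkoxide so released closes the ring 5-exo in the same flask to give 11.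

Step 4 (cross-metathesis). The alkene of 8 is branched at the allylic carbon and may react slowly, and any alkene migration destroys C3. The fallback sets out from 8 and comes back at 9. 4-Iodo-2-methoxyphenol is acylated with 2 (Et3N, DMAP, CH2Cl2) to 4-iodo-2-methoxyphenyl pivalate F3. A Mizoroki–Heck arylation of 8 with F3 under ligand-free Jeffery conditions (Pd(OAc)2, Bu4NCl, NaHCO3, DMF, 50 °C) then places the aryl group on the terminal carbon. β-Hydride elimination toward the new benzylic position gives the conjugated E-styrene 9.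

Step 3 (asymmetric allylboration). The γ-aryl boronate is less reactive than a crotylboronate, so a slow catalysed reaction or a competing uncatalysed one could erode the enantiomeric excess. The fallback sets out from 6 and comes back at 8. It uses stereodivergent dual iridium/amine catalysis (Carreira type) in place of boron chemistry. Vanillin is acylated with 2 to 4-formyl-2-methoxyphenyl pivalate F4. Addition of CH2=CHMgBr in THF at −78 °C gives the racemic allylic alcohol 4-(1-hydroxyprop-2-en-1-yl)-2-methoxyphenyl pivalate F5. F5 and 6 are then coupled with [Ir(cod)Cl]2, a chiral phosphoramidite–olefin ligand, a diarylprolinol trimethylsilyl ether and dimethyl hydrogen phosphate in 1,2-dichloroethane. The iridium allyl complex sets the aryl-bearing carbon and the enamine of 6 sets the oxygen-bearing carbon, and the catalyst pair is chosen to give the aldehyde (2S,3R)-2-(tert-butyldimethylsilyloxy)-3-(3-methoxy-4-pivaloyloxyphenyl)pent-4-enal F6. NaBH4 in MeOH reduces F6 to the primary alcohol (2S,3R)-2-(tert-butyldimethylsilyloxy)-3-(3-methoxy-4-pivaloyloxyphenyl)pent-4-en-1-ol F7, and HCl in MeOH removes the silyl group to give 8.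

**Further compounds**

F1 | step 5 | bis(triethylsilyl) ether of 9 | CC[Si](CC)(CC)OC[C@@H](O[Si](CC)(CC)CC)[C@H](/C=C/c1ccc(OC(=O)C(C)(C)C)c(OC)c1)c1ccc(OC(=O)C(C)(C)C)c(OC)c1
F2 | step 5 | trans-epoxide of F1 with the epoxide configuration of 10 | CC[Si](CC)(CC)OC[C@@H](O[Si](CC)(CC)CC)[C@@H](c1ccc(OC(=O)C(C)(C)C)c(OC)c1)[C@H]1O[C@@H]1c1ccc(OC(=O)C(C)(C)C)c(OC)c1
F3 | step 4 | 4-iodo-2-methoxyphenyl pivalate | COc1cc(I)ccc1OC(=O)C(C)(C)C
F4 | step 3 | 4-formyl-2-methoxyphenyl pivalate | COc1cc(C=O)ccc1OC(=O)C(C)(C)C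
F5 | step 3 | racemic 4-(1-hydroxyprop-2-en-1-yl)-2-methoxyphenyl pivalate | C=CC(O)c1ccc(OC(=O)C(C)(C)C)c(OC)c1
F6 | step 3 | (2S,3R)-2-(tert-butyldimethylsilyloxy)-3-(3-methoxy-4-pivaloyloxyphenyl)pent-4-enal | O=C[C@@H](O[Si](C)(C)C(C)(C)C)[C@H](C=C)c1ccc(OC(=O)C(C)(C)C)c(OC)c1
F7 | step 3 | (2S,3R)-2-(tert-butyldimethylsilyloxy)-3-(3-methoxy-4-pivaloyloxyphenyl)pent-4-en-1-ol | OC[C@@H](O[Si](C)(C)C(C)(C)C)[C@H](C=C)c1ccc(OC(=O)C(C)(C)C)c(OC)c1
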